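**Plan**

1. Numbering: C6 is the pentyl-bearing CH, C7 its CH2, C8=C9 the alkene of ring A (CH2OH on C9), C10=C11 the alkene of ring B (C6 on C10, 2-oxohexyl on C11). Rings A and B are both 2,3-dialkylmaleic anhydrides, so each equals an internal alkyne that has taken up two CO; this feature makes the key step possible.
2. Retrosynthesis: both anhydrides are opened to methyl esters and the four bonds from C8, C9, C10 and C11 to their carbonyl carbons are cut together. This leads to a 1,5-diyne with the alcohol as PMB ether and the ketone as dioxolane.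
3. The diyne is cut further at C11–CH2 (acetylide plus 1,2-epoxyhexane), at C10≡C11 (Corey–Fuchs homologation of an aldehyde) and at C6–C7 (enolate alkylation with a butynediol-derived propargylic bromide).
4. Forward: C6–C7 is joined first, then C10≡C11 and C11–CH2, then all four carbonyl carbons are added in one carbonylation that closes no ring. Rings A and B both close in step 12 on acidification, and the PMB ether is removed last.
5. Stereochemistry: C6 is the only stereocentre. It is set as (S) in step 4 by Evans alkylation under control of (R)-4-benzyl-2-oxazolidinone and is carried through unchanged.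

Key step: step 11

Assumption: 1,2-epoxyhexane is used as the racemate because its carbinol carbon becomes the ketone carbon, and the target is taken to persist as the drawn hydroxymethyl bis-anhydride, since acyl transfer from ring A to the C9 CH2OH would need a bridged transition state across C8=C9.

**Route**

Step 1
Reactants: 1 (R)-4-benzyl-2-oxazolidinone; 2 heptanoyl chloride
Product: 4 (R)-4-benzyl-3-heptanoyl-1,3-oxazolidin-2-one, via N-lithio oxazolidinone 3 (not isolated)
Conditions: n-BuLi, THF, −78 °C; then 2, −78 → 0 °C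
Reagents that add atoms: none
Why: N-acylation of the lithiated oxazolidinone by an acid chloride is the standard way to load an Evans auxiliary and creates no stereocentre.

Step 2
Reactants: 5 but-2-yne-1,4-diol (threefold excess)
Product: 7 4-[(4-methoxybenzyl)oxy]but-2-yn-1-ol, via monosodium alkoxide 6 (not isolated)
Conditions: NaH, DMF, 0 °C; then 4-MeOC6H4CH2Cl, Bu4NI (cat.), 0 °C → rt
Reagents that add atoms: 4-methoxybenzyl chloride, COc1ccc(CCl)cc1
Why: Williamson ether synthesis on the mono-alkoxide of a symmetrical diol used in excess should favour the mono-PMB ether, which is separable from diol and bis-ether.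

Step 3
Reactants: 7 4-[(4-methoxybenzyl)oxy]but-2-yn-1-ol
Product: 8 1-{[(4-bromobut-2-yn-1-yl)oxy]methyl}-4-methoxybenzene
Conditions: CBr4, PPh3, CH2Cl2, 0 °C
Reagents that add atoms: carbon tetrabromide, BrC(Br)(Br)Br
Why: Appel bromination converts the primary propargylic alcohol into the bromide by SN2 displacement of the oxyphosphonium group under neutral conditions that spare the PMB ether.

Step 4
Reactants: 4 (R)-4-benzyl-3-heptanoyl-1,3-oxazolidin-2-one; 8 1-{[(4-bromobut-2-yn-1-yl)oxy]methyl}-4-methoxybenzene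
Product: 10 (R)-4-benzyl-3-{(S)-6-[(4-methoxybenzyl)oxy]-2-pentylhex-4-ynoyl}-1,3-oxazolidin-2-one, via sodium (Z)-enolate 9 (not isolated)
Conditions: NaN(SiMe3)2, THF, −78 °C; then 8, −78 → −40 °C
Reagents that add atoms: none
Why: In this Evans asymmetric alkylation the chelated (Z)-sodium enolate should be attacked by the reactive propargylic bromide on the face opposite the C4 benzyl group, which with the (R)-auxiliary sets C6 as (S) while forming the C6–C7 bond.

Step 5
Reactants: 10 (R)-4-benzyl-3-{(S)-6-[(4-methoxybenzyl)oxy]-2-pentylhex-4-ynoyl}-1,3-oxazolidin-2-one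
Product: 11 (S)-6-[(4-methoxybenzyl)oxy]-2-pentylhex-4-yn-1-ol
Conditions: LiBH4, H2O (1 equiv), Et2O, 0 °C
Reagents that add atoms: none
Why: Reductive cleavage of the N-acyl oxazolidinone with LiBH4 attacks the exocyclic carbonyl, giving the primary alcohol and releasing the auxiliary without touching the alkyne, the PMB ether or C6.

Step 6
Reactants: 11 (S)-6-[(4-methoxybenzyl)oxy]-2-pentylhex-4-yn-1-ol
Product: 12 (S)-6-[(4-methoxybenzyl)oxy]-2-pentylhex-4-ynal
Conditions: Dess–Martin periodinane, NaHCO3, CH2Cl2, 0 °C → rt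
Reagents that add atoms: none
Why: Buffered Dess–Martin oxidation gives the α-branched aldehyde under near-neutral conditions that should not epimerise C6.

Step 7
Reactants: 12 (S)-6-[(4-methoxybenzyl)oxy]-2-pentylhex-4-ynal
Product: 13 (S)-1,1-dibromo-7-[(4-methoxybenzyl)oxy]-3-pentylhept-1-en-5-yne
Conditions: CBr4, PPh3, Zn, CH2Cl2, rt; then 12, 0 °C → rt
Reagents that add atoms: carbon tetrabromide, BrC(Br)(Br)Br
Why: The first stage of the Corey–Fuchs sequence is a Wittig reaction of Ph3P=CBr2, preformed with Zn so that neither amine base nor HBr meets the epimerisable aldehyde.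

Step 8
Reactants: 13 (S)-1,1-dibromo-7-[(4-methoxybenzyl)oxy]-3-pentylhept-1-en-5-yne; 14 1,2-epoxyhexane (racemic)
Product: 16 (9S)-13-[(4-methoxybenzyl)oxy]-9-pentyltrideca-7,11-diyn-5-ol (both C5 epimers), via lithium acetylide 15 (not isolated)
Conditions: n-BuLi (2.1 equiv), THF, −78 → −20 °C; then −78 °C, BF3·OEt2, 14
Reagents that add atoms: none
Why: The second Corey–Fuchs stage (Br/Li exchange, Fritsch–Buttenberg–Wiechell rearrangement, deprotonation) gives the lithium acetylide, which opens the BF3-activated terminal epoxide at its CH2 to form C10≡C11 and the C11–CH2 bond, the new carbinol centre being left unassigned because it is oxidised next.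

Step 9
Reactants: 16 (9S)-13-[(4-methoxybenzyl)oxy]-9-pentyltrideca-7,11-diyn-5-ol
Product: 17 (S)-13-[(4-methoxybenzyl)oxy]-9-pentyltrideca-7,11-diyn-5-one
Conditions: Dess–Martin periodinane, NaHCO3, CH2Cl2, 0 °C; crude product filtered and used at once
Reagents that add atoms: none
Why: Buffered Dess–Martin oxidation of a homopropargylic alcohol is the usual entry to β,γ-alkynyl ketones and avoids the amine bases that would isomerise the product to an allenyl ketone.

Step 10
Reactants: 17 (S)-13-[(4-methoxybenzyl)oxy]-9-pentyltrideca-7,11-diyn-5-one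
Product: 18 2-butyl-2-{(S)-8-[(4-methoxybenzyl)oxy]-4-pentylocta-2,6-diyn-1-yl}-1,3-dioxolane
Conditions: Me3SiOCH2CH2OSiMe3, Me3SiOTf (cat.), CH2Cl2, −78 → −20 °C; pyridine quench
Reagents that add atoms: 1,2-bis(trimethylsilyloxy)ethane, C[Si](C)(C)OCCO[Si](C)(C)C
Why: Noyori ketalisation (aprotic silyl-transfer acetalisation at low temperature) forms the dioxolane without protic acid or base, the conditions under which β,γ-unsaturated ketones are ketalised without migration of the unsaturation.

Step 11
Reactants: 18 2-butyl-2-{(S)-8-[(4-methoxybenzyl)oxy]-4-pentylocta-2,6-diyn-1-yl}-1,3-dioxolane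
Product: 19 tetramethyl (2Z,5S,6Z)-8-(2-butyl-1,3-dioxolan-2-yl)-1-[(4-methoxybenzyl)oxy]-5-pentylocta-2,6-diene-2,3,6,7-tetracarboxylate
Conditions: PdI2 (10 mol%), KI (1 equiv), CO/air (4:1, 40 atm), MeOH, 80 °C
Reagents that add atoms: carbon monoxide, [C-]#[O+]; methanol, CO
Why: PdI2 with CO and methanol forms an iodo(methoxycarbonyl)palladium species (divalent palladium) that adds syn across a triple bond; CO then inserts into the vinyl–palladium bond and methanolysis of the acyl releases the (Z)-diester, HI and zerovalent palladium, which the iodine formed from HI and air returns to PdI2. The closest known reaction type is the PdI2/KI-catalysed oxidative bis-alkoxycarbonylation of alkynes to maleic diesters, which is slower for internal dialkyl alkynes than for terminal ones (hence the raised loading, pressure and temperature) and is here run on two such alkynes in one molecule. No ring closes (rings A and B close only in step 12) and no stereocentre is formed; the (Z) geometry of C8=C9 and C10=C11 follows from the syn addition, and C6 is only a propargylic spectator. The selectivity needed is that each vinylpalladium takes up CO instead of the other alkyne or the loss of the allylic PMB-oxy group: the 1,5-diyne spacing would make carbopalladation of the second alkyne a 4-exo or 5-endo closure, and CO pressure makes insertion the faster path. The regiochemistry of the first addition does not matter because both alkyne carbons end up bearing CO2Me, and the dioxolane and PMB ether offer no OH or NH that could divert the acylpalladium into a lactone.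

Step 12
Reactants: 19 tetramethyl (2Z,5S,6Z)-8-(2-butyl-1,3-dioxolan-2-yl)-1-[(4-methoxybenzyl)oxy]-5-pentylocta-2,6-diene-2,3,6,7-tetracarboxylate
Product: 22 3-{(2S)-1-[4-{[(4-methoxybenzyl)oxy]methyl}-2,5-dioxo-2,5-dihydrofuran-3-yl]heptan-2-yl}-4-(2-oxohexyl)furan-2,5-dione, via tetralithium tetracarboxylate 20 (not isolated), via ketal bis-anhydride 21 (not isolated)
Conditions: LiOH, THF/MeOH/H2O, 50 °C; then 1 M HCl (pH 1), THF, rt; toluene azeotrope
Reagents that add atoms: lithium hydroxide, [Li+].[OH-]; water, O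
Why: Saponification followed by acidification relies on the spontaneous dehydrative closure of 2,3-dialkylmaleic acids to their anhydrides at low pH (rings A and B), the same aqueous acid hydrolyses the dioxolane, and the PMB ether keeps the C9 CH2OH from lactonising onto the C8 carboxyl.

Step 13
Reactants: 22 3-{(2S)-1-[4-{[(4-methoxybenzyl)oxy]methyl}-2,5-dioxo-2,5-dihydrofuran-3-yl]heptan-2-yl}-4-(2-oxohexyl)furan-2,5-dione
Product: 23 3-{(2S)-1-[4-(hydroxymethyl)-2,5-dioxo-2,5-dihydrofuran-3-yl]heptan-2-yl}-4-(2-oxohexyl)furan-2,5-dione (CNP0537712.1)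
Conditions: DDQ, CH2Cl2/H2O, 0 °C → rt
Reagents that add atoms: none
Why: Oxidative PMB ether cleavage with DDQ (benzylic hydride abstraction, then hydrolysis of the oxocarbenium ion) runs without base, so both dialkylmaleic anhydrides should stay closed and C6 is untouched.

**Compound list**

1 | (R)-4-benzyl-2-oxazolidinone | O=C1N[C@H](Cc2ccccc2)CO1 | starting material
2 | heptanoyl chloride | CCCCCCC(=O)Cl | starting material
3 | N-lithio-(R)-4-benzyl-2-oxazolidinone (formed in the flask) | [Li+].O=C1[N-][C@H](Cc2ccccc2)CO1 | intermediate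
4 | (R)-4-benzyl-3-heptanoyl-1,3-oxazolidin-2-one | CCCCCCC(=O)N1[C@H](Cc2ccccc2)COC1=O | intermediate
5 | but-2-yne-1,4-diol | OCC#CCO | starting material
6 | monosodium alkoxide of but-2-yne-1,4-diol (formed in the flask) | [Na+].[O-]CC#CCO | intermediate
7 | 4-[(4-methoxybenzyl)oxy]but-2-yn-1-ol | OCC#CCOCc1ccc(OC)cc1 | intermediate
8 | 1-{[(4-bromobut-2-yn-1-yl)oxy]methyl}-4-methoxybenzene | BrCC#CCOCc1ccc(OC)cc1 | intermediate
9 | sodium (Z)-enolate of 4 (formed in the flask) | CCCCC/C=C(\[O-])N1[C@H](Cc2ccccc2)COC1=O.[Na+] | intermediate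
10 | (R)-4-benzyl-3-{(S)-6-[(4-methoxybenzyl)oxy]-2-pentylhex-4-ynoyl}-1,3-oxazolidin-2-one | CCCCC[C@@H](CC#CCOCc1ccc(OC)cc1)C(=O)N1[C@H](Cc2ccccc2)COC1=O | intermediate
11 | (S)-6-[(4-methoxybenzyl)oxy]-2-pentylhex-4-yn-1-ol | CCCCC[C@@H](CC#CCOCc1ccc(OC)cc1)CO | intermediate
12 | (S)-6-[(4-methoxybenzyl)oxy]-2-pentylhex-4-ynal | CCCCC[C@@H](CC#CCOCc1ccc(OC)cc1)C=O | intermediate
13 | (S)-1,1-dibromo-7-[(4-methoxybenzyl)oxy]-3-pentylhept-1-en-5-yne | CCCCC[C@@H](CC#CCOCc1ccc(OC)cc1)C=C(Br)Br | intermediate
14 | 1,2-epoxyhexane (2-butyloxirane, racemic) | CCCCC1CO1 | starting material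
15 | [(S)-7-[(4-methoxybenzyl)oxy]-3-pentylhepta-1,5-diyn-1-yl]lithium (formed in the flask) | CCCCC[C@@H](CC#CCOCc1ccc(OC)cc1)C#C[Li] | intermediate
16 | (9S)-13-[(4-methoxybenzyl)oxy]-9-pentyltrideca-7,11-diyn-5-ol (both C5 epimers) | CCCCC[C@@H](CC#CCOCc1ccc(OC)cc1)C#CCC(O)CCCC | intermediate
17 | (S)-13-[(4-methoxybenzyl)oxy]-9-pentyltrideca-7,11-diyn-5-one | CCCCC[C@@H](CC#CCOCc1ccc(OC)cc1)C#CCC(=O)CCCC | intermediate
18 | 2-butyl-2-{(S)-8-[(4-methoxybenzyl)oxy]-4-pentylocta-2,6-diyn-1-yl}-1,3-dioxolane | CCCCC[C@@H](CC#CCOCc1ccc(OC)cc1)C#CCC1(CCCC)OCCO1 | intermediate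
19 | tetramethyl (2Z,5S,6Z)-8-(2-butyl-1,3-dioxolan-2-yl)-1-[(4-methoxybenzyl)oxy]-5-pentylocta-2,6-diene-2,3,6,7-tetracarboxylate | CCCCC[C@@H](C/C(C(=O)OC)=C(COCc1ccc(OC)cc1)/C(=O)OC)/C(C(=O)OC)=C(CC1(CCCC)OCCO1)/C(=O)OC | intermediate
20 | tetralithium (2Z,5S,6Z)-8-(2-butyl-1,3-dioxolan-2-yl)-1-[(4-methoxybenzyl)oxy]-5-pentylocta-2,6-diene-2,3,6,7-tetracarboxylate (formed in the flask) | CCCCC[C@@H](C/C(C(=O)[O-])=C(COCc1ccc(OC)cc1)/C(=O)[O-])/C(C(=O)[O-])=C(CC1(CCCC)OCCO1)/C(=O)[O-].[Li+].[Li+].[Li+].[Li+] | intermediate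
21 | 3-{(2S)-1-[4-{[(4-methoxybenzyl)oxy]methyl}-2,5-dioxo-2,5-dihydrofuran-3-yl]heptan-2-yl}-4-[(2-butyl-1,3-dioxolan-2-yl)methyl]furan-2,5-dione (formed in the flask) | CCCCC[C@@H](CC1=C(COCc2ccc(OC)cc2)C(=O)OC1=O)C1=C(CC2(CCCC)OCCO2)C(=O)OC1=O | intermediate
22 | 3-{(2S)-1-[4-{[(4-methoxybenzyl)oxy]methyl}-2,5-dioxo-2,5-dihydrofuran-3-yl]heptan-2-yl}-4-(2-oxohexyl)furan-2,5-dione | CCCCC[C@@H](CC1=C(COCc2ccc(OC)cc2)C(=O)OC1=O)C1=C(CC(=O)CCCC)C(=O)OC1=O | intermediate
23 | 3-{(2S)-1-[4-(hydroxymethyl)-2,5-dioxo-2,5-dihydrofuran-3-yl]heptan-2-yl}-4-(2-oxohexyl)furan-2,5-dione | CCCCC[C@@H](CC1=C(CO)C(=O)OC1=O)C1=C(CC(=O)CCCC)C(=O)OC1=O | target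

**Count and risks**

Total step count: 13. Longest linear sequence: 12 steps (from but-2-yne-1,4-diol 5 through steps 2–13).

Steps most likely to fail:

Step 11. The methoxycarbonyl-palladation of two internal dialkyl alkynes may be too slow, above all at the hindered C10≡C11 unit, so the reaction could stall after one carbonylation; the HI formed in methanol could also cause ketal exchange. The fallback sets out from diyne 18. Platinum-catalysed syn-diboration of both triple bonds (bis(pinacolato)diboron, Pt(PPh3)4, DMF, 80 °C) should give 2,2',2'',2'''-[(2Z,5S,6Z)-8-(2-butyl-1,3-dioxolan-2-yl)-1-[(4-methoxybenzyl)oxy]-5-pentylocta-2,6-diene-2,3,6,7-tetrayl]tetrakis(4,4,5,5-tetramethyl-1,3,2-dioxaborolane) F1, with the cis geometry fixed by the syn addition. Oxidative methoxycarbonylation of the four alkenyl C–B bonds (Pd(OAc)2, PPh3, p-benzoquinone, CO 1 atm, MeOH, rt) then returns to the route at tetraester 19.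

Step 10. The β,γ-alkynyl ketone may undergo prototropic isomerisation to the conjugated allenyl ketone during ketalisation, or already during isolation after step 9. The fallback never frees the ketone and sets out from dibromoalkene 13. n-BuLi (2 equiv) gives acetylide 15, which is trapped with paraformaldehyde to give (S)-8-[(4-methoxybenzyl)oxy]-4-pentylocta-2,6-diyn-1-ol F2. Appel bromination (CBr4, PPh3) gives (S)-1-{[(8-bromo-5-pentylocta-2,6-diyn-1-yl)oxy]methyl}-4-methoxybenzene F3. 2-Butyl-1,3-dithiane F4 (from pentanal and propane-1,3-dithiol, BF3·OEt2) is lithiated with n-BuLi in THF at −30 °C and alkylated with F3 to give 2-butyl-2-{(S)-8-[(4-methoxybenzyl)oxy]-4-pentylocta-2,6-diyn-1-yl}-1,3-dithiane F5. Oxidative exchange of the dithiane for the dioxolane with PhI(OCOCF3)2 and ethylene glycol in MeCN returns to the route at ketal 18.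

Step 12. Hydroxide may deprotonate the vinylogous γ-positions of the maleates, leading to double-bond migration, epimerisation at C6 or β-elimination of the PMB-oxy group; hydrolysis of the hindered esters may also stay incomplete. The fallback sets out from tetraester 19 and cleaves the O–CH3 bonds instead of the acyl–oxygen bonds: anhydrous LiI in refluxing ethyl acetate removes the four methyl groups by SN2 attack of iodide, so no hydroxide meets the substrate. This returns to the route at the tetralithium salt 20, which is acidified as in step 12; the fallback makes no compound outside the compound list, F0.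

**Further compounds**

F1 | step 11 | 2,2',2'',2'''-[(2Z,5S,6Z)-8-(2-butyl-1,3-dioxolan-2-yl)-1-[(4-methoxybenzyl)oxy]-5-pentylocta-2,6-diene-2,3,6,7-tetrayl]tetrakis(4,4,5,5-tetramethyl-1,3,2-dioxaborolane) | CCCCC[C@@H](C/C(B1OC(C)(C)C(C)(C)O1)=C(COCc1ccc(OC)cc1)/B1OC(C)(C)C(C)(C)O1)/C(B1OC(C)(C)C(C)(C)O1)=C(CC1(CCCC)OCCO1)/B1OC(C)(C)C(C)(C)O1
F2 | step 10 | (S)-8-[(4-methoxybenzyl)oxy]-4-pentylocta-2,6-diyn-1-ol | CCCCC[C@@H](CC#CCOCc1ccc(OC)cc1)C#CCO
F3 | step 10 | (S)-1-{[(8-bromo-5-pentylocta-2,6-diyn-1-yl)oxy]methyl}-4-methoxybenzene | CCCCC[C@@H](CC#CCOCc1ccc(OC)cc1)C#CCBr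
F4 | step 10 | 2-butyl-1,3-dithiane | CCCCC1SCCCS1
F5 | step 10 | 2-butyl-2-{(S)-8-[(4-methoxybenzyl)oxy]-4-pentylocta-2,6-diyn-1-yl}-1,3-dithiane | CCCCC[C@@H](CC#CCOCc1ccc(OC)cc1)C#CCC1(CCCC)SCCCS1
F0 | step 12 | none | none
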